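**Retrosynthetic overview**
- Target 17 comes from 16 by removal of both benzyl groups; 16 comes from the 5-O-benzyl flavone 13 by C3 hydroxylation (C3–H → C3–Li → C3–B → C3–OH); 13 comes from the 5-hydroxyflavone 12.
- Key disconnection of 12: C4a–C4, C4–C3 and O1–C2 are cut together, giving aryl iodide 6, carbon monoxide 9 and alkyne 8. The pyranone (ring C) is the only ring built; rings A and B are bought in.
- Structural feature: in ring A (C4a, C5, C6, C7, C8, C8a) the oxygens on C5 and C8a (O1) flank C4a, and the 6,7,8-trimethoxy block is symmetric about the C4a···C7 axis. The A-ring piece, 2-iodo-4,5,6-trimethoxyresorcinol, therefore has a mirror plane; it is carried into the key step as its diacetate 6, and whichever oxygen closes becomes O1 while the other becomes the C5 hydroxyl.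
- 6 comes from 1,2,3-trimethoxybenzene 1 by 4,6-dibromination, double borylation, oxidation, and one-pot iodination/acetylation; 8 comes from 4-(benzyloxy)benzaldehyde 7 by Ohira–Bestmann homologation.

Key step: step 6

Remark: the target has no stereocentre, so the route delivers the single achiral compound as drawn and no enantiocontrol is involved.

**Step 1**
Reactants: 1 1,2,3-trimethoxybenzene
Product: 2 4,6-dibromo-1,2,3-trimethoxybenzene
Conditions: NBS (2.1 equiv), MeCN, 0 °C → rt
Reagents that add atoms: N-bromosuccinimide O=C1CCC(=O)N1Br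
Why: Electrophilic aromatic bromination, in which the two outer methoxy groups direct ortho/para to C4 and then C6, while C5 is activated only by the twisted central methoxy group.

**Step 2**
Reactants: 2 4,6-dibromo-1,2,3-trimethoxybenzene
Product: 3 2,2'-(4,5,6-trimethoxy-1,3-phenylene)bis(4,4,5,5-tetramethyl-1,3,2-dioxaborolane)
Conditions: B2pin2 (2.6 equiv), Pd(dppf)Cl2·CH2Cl2 (5 mol%), KOAc (6 equiv), dioxane, 95 °C
Reagents that add atoms: bis(pinacolato)diboron CC1(C)OB(B2OC(C)(C)C(C)(C)O2)OC1(C)C
Why: Twofold Miyaura borylation of an aryl dibromide, where each C–Br has only one ortho substituent and acetate as base avoids Suzuki homocoupling.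

**Step 3**
Reactants: 3 2,2'-(4,5,6-trimethoxy-1,3-phenylene)bis(4,4,5,5-tetramethyl-1,3,2-dioxaborolane)
Product: 4 4,5,6-trimethoxybenzene-1,3-diol
Conditions: 30% aq H2O2, aq NaOH, degassed THF, 0 °C, Ar; aq NH4Cl work-up
Reagents that add atoms: hydrogen peroxide OO
Why: Oxidation of the aryl boronates by hydroperoxide with 1,2-aryl migration from boron to oxygen puts each hydroxyl exactly where bromine stood; the diol is meta, so it cannot form a quinone directly, and should survive brief cold treatment under argon.

**Step 4**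
Reactants: 4 4,5,6-trimethoxybenzene-1,3-diol
Product: 6 2-iodo-4,5,6-trimethoxy-1,3-phenylene diacetate, via 2-iodo-4,5,6-trimethoxybenzene-1,3-diol 5 (not isolated)
Conditions: NIS (1.0 equiv), MeCN, 0 °C, dark; then pyridine, Ac2O (4 equiv), DMAP (cat.), 0 °C → rt
Reagents that add atoms: N-iodosuccinimide O=C1CCC(=O)N1I; acetic anhydride CC(=O)OC(C)=O
Why: The only ring CH lies ortho to both hydroxyls and is iodinated by electrophilic aromatic substitution, and immediate O-acetylation masks the electron-rich iodoresorcinol before it can lose iodine or oxidise, giving a bench-stable, still mirror-symmetric iodide.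

**Step 5**
Reactants: 7 4-(benzyloxy)benzaldehyde
Product: 8 1-(benzyloxy)-4-ethynylbenzene
Conditions: dimethyl (1-diazo-2-oxopropyl)phosphonate (1.3 equiv), K2CO3 (2 equiv), MeOH, rt
Reagents that add atoms: dimethyl (1-diazo-2-oxopropyl)phosphonate (Ohira–Bestmann reagent) COP(=O)(OC)C(=[N+]=[N-])C(C)=O
Why: Ohira–Bestmann (Seyferth–Gilbert) homologation, in which the diazomethylphosphonate anion made in situ olefinates the aldehyde and the diazoalkene loses nitrogen with a 1,2-hydride shift to give the terminal alkyne; the benzyl ether is untouched.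

**Step 6**
Reactants: 6 2-iodo-4,5,6-trimethoxy-1,3-phenylene diacetate; 8 1-(benzyloxy)-4-ethynylbenzene; 9 carbon monoxide
Product: 12 4'-(benzyloxy)-5-hydroxy-6,7,8-trimethoxyflavone, via ynone diacetate 10 (not isolated), via diethylamino enone 11 (not isolated)
Conditions: PdCl2(PPh3)2 (5 mol%), dppp (5 mol%), thiourea (5 mol%), Et2NH, DBU (3 equiv), CO (1 atm), 45 °C
Reagents that add atoms: none
Why: Pd(0) adds oxidatively to the C–I bond of 6, CO inserts to give an aroylpalladium iodide, and amine-assisted alkynyl transfer from 8 followed by reductive elimination releases ynone 10, which creates C4a–C4 and C4–C3. Diethylamine then adds to the ynone and cleaves both aryl acetates to give β-amino enone 11, whose phenol attacks the β-carbon and expels the amine, forming O1–C2. The pyranone ring is thereby closed in the 6-endo mode (6-endo-dig with respect to the ynone, carried out as an addition–elimination on the enaminone). The closest known reaction type is the palladium–thiourea–dppp catalysed carbonylative annulation of o-iodophenol acetates with terminal arylacetylenes to flavones. The selectivity needed is 6-endo over 5-exo (aurone) closure and carbonylative over direct alkynylation: the acetates keep the phenol masked until the amine has converted the ynone into the enaminone, and the doubly ortho-substituted arylpalladium should insert CO readily in a CO-saturated medium. No regiochemical or stereochemical question arises, because the mirror plane of 6 through C2 and C5 makes the two acetoxy groups equivalent and the product has no stereocentre.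

**Step 7**
Reactants: 12 4'-(benzyloxy)-5-hydroxy-6,7,8-trimethoxyflavone
Product: 13 4',5-bis(benzyloxy)-6,7,8-trimethoxyflavone
Conditions: BnBr (1.5 equiv), K2CO3 (3 equiv), TBAI (cat.), DMF, 70 °C
Reagents that add atoms: benzyl bromide BrCc1ccccc1
Why: Williamson etherification, where warm K2CO3/DMF is enough to break the C5–OH···O=C4 chelate and remove the acidic proton that would otherwise consume the amide base in the next step.

**Step 8**
Reactants: 13 4',5-bis(benzyloxy)-6,7,8-trimethoxyflavone
Product: 16 4',5-bis(benzyloxy)-3-hydroxy-6,7,8-trimethoxyflavone, via 3-lithioflavone 14 (not isolated), via dimethyl flavon-3-ylboronate 15 (not isolated)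
Conditions: LDA (1.5 equiv), THF, −78 °C; B(OMe)3 (3 equiv), −78 → 0 °C; AcOH, 30% aq H2O2, 0 °C → rt
Reagents that add atoms: hydrogen peroxide OO
Why: Lithiation–borylation–oxidation of a flavone, in which LDA removes the vinylic C3–H (acidified by the C4 carbonyl and ring oxygen), the borate trap fixes the site and acidic peroxide converts C–B into C–OH at the same carbon; benzyl and methyl aryl ethers should be inert to LDA at −78 °C.

**Step 9**
Reactants: 16 4',5-bis(benzyloxy)-3-hydroxy-6,7,8-trimethoxyflavone
Product: 17 3,5,4'-trihydroxy-6,7,8-trimethoxyflavone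
Conditions: H2 (1 atm), 10% Pd/C, THF/MeOH, rt
Reagents that add atoms: none
Why: Catalytic hydrogenolysis cleaves both benzylic C–O bonds, while the methyl ethers and the fully conjugated flavonol C2=C3 bond are not reduced at ambient pressure.

**Compound list**
1 | 1,2,3-trimethoxybenzene | COc1cccc(OC)c1OC | starting material
2 | 4,6-dibromo-1,2,3-trimethoxybenzene | COc1c(Br)cc(Br)c(OC)c1OC | intermediate
3 | 2,2'-(4,5,6-trimethoxy-1,3-phenylene)bis(4,4,5,5-tetramethyl-1,3,2-dioxaborolane) | COc1c(B2OC(C)(C)C(C)(C)O2)cc(B2OC(C)(C)C(C)(C)O2)c(OC)c1OC | intermediate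
4 | 4,5,6-trimethoxybenzene-1,3-diol | COc1c(O)cc(O)c(OC)c1OC | intermediate
5 | 2-iodo-4,5,6-trimethoxybenzene-1,3-diol | COc1c(O)c(I)c(O)c(OC)c1OC | intermediate
6 | 2-iodo-4,5,6-trimethoxy-1,3-phenylene diacetate | COc1c(OC(C)=O)c(I)c(OC(C)=O)c(OC)c1OC | intermediate
7 | 4-(benzyloxy)benzaldehyde | O=Cc1ccc(OCc2ccccc2)cc1 | starting material
8 | 1-(benzyloxy)-4-ethynylbenzene | C#Cc1ccc(OCc2ccccc2)cc1 | intermediate
9 | carbon monoxide | [C-]#[O+] | starting material
10 | 2-{3-[4-(benzyloxy)phenyl]prop-2-ynoyl}-4,5,6-trimethoxy-1,3-phenylene diacetate | COc1c(OC(C)=O)c(C(=O)C#Cc2ccc(OCc3ccccc3)cc2)c(OC(C)=O)c(OC)c1OC | intermediate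
11 | (E)-3-[4-(benzyloxy)phenyl]-3-(diethylamino)-1-(2,6-dihydroxy-3,4,5-trimethoxyphenyl)prop-2-en-1-one | CCN(CC)/C(=C/C(=O)c1c(O)c(OC)c(OC)c(OC)c1O)c1ccc(OCc2ccccc2)cc1 | intermediate
12 | 4'-(benzyloxy)-5-hydroxy-6,7,8-trimethoxyflavone | O=c1cc(-c2ccc(OCc3ccccc3)cc2)oc2c(OC)c(OC)c(OC)c(O)c12 | intermediate
13 | 4',5-bis(benzyloxy)-6,7,8-trimethoxyflavone | O=c1cc(-c2ccc(OCc3ccccc3)cc2)oc2c(OC)c(OC)c(OC)c(OCc3ccccc3)c12 | intermediate
14 | 4',5-bis(benzyloxy)-3-lithio-6,7,8-trimethoxyflavone | [Li]c1c(-c2ccc(OCc3ccccc3)cc2)oc2c(OC)c(OC)c(OC)c(OCc3ccccc3)c2c1=O | intermediate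
15 | dimethyl [4',5-bis(benzyloxy)-6,7,8-trimethoxy-4-oxo-4H-chromen-3-yl]boronate | COB(OC)c1c(-c2ccc(OCc3ccccc3)cc2)oc2c(OC)c(OC)c(OC)c(OCc3ccccc3)c2c1=O | intermediate
16 | 4',5-bis(benzyloxy)-3-hydroxy-6,7,8-trimethoxyflavone | O=c1c(O)c(-c2ccc(OCc3ccccc3)cc2)oc2c(OC)c(OC)c(OC)c(OCc3ccccc3)c12 | intermediate
17 | 3,5,4'-trihydroxy-6,7,8-trimethoxyflavone | COc1c(OC)c(O)c2c(=O)c(O)c(-c3ccc(O)cc3)oc2c1OC | target

**Step count**
Total steps: 9. Longest linear sequence: 8 steps (steps 1, 2, 3, 4, 6, 7, 8, 9); step 5 is a one-step side branch.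

**Steps most likely to fail**

Step 6. The hindered aroylpalladium may be intercepted by diethylamine (amide formation), alkynylation may proceed without CO insertion, early acetate loss may be followed by loss of iodine from the very electron-rich ring, or closure may go 5-exo to the aurone. Fallback: from 4, C-acetylation at the lone ring CH (AcOH, BF3·OEt2, 70 °C) should give 1-(2,6-dihydroxy-3,4,5-trimethoxyphenyl)ethan-1-one F1. Its lithium polyanion (LiHMDS, 4 equiv, THF, −78 °C) is C-acylated with 4-(benzyloxy)benzoyl chloride to give 1-[4-(benzyloxy)phenyl]-3-(2,6-dihydroxy-3,4,5-trimethoxyphenyl)propane-1,3-dione F2, the Baker–Venkataraman-type diketone. Acid-catalysed cyclodehydration (cat. p-TsOH, toluene, 80 °C), in which the two phenols are again equivalent, returns to the route at 12.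

Step 8. Deprotonation may be incomplete or unselective (benzylic metalation of a benzyl ether, or addition of the amide to C2), and the α-keto vinyl boronate may protodeboronate before it is oxidised. Fallback: from 13, epoxidation of the C2=C3 bond with dimethyldioxirane (acetone/CH2Cl2, 0 °C) should give racemic, cis-fused 4',5-bis(benzyloxy)-6,7,8-trimethoxyflavone 2,3-epoxide F3. Catalytic p-TsOH in CH2Cl2 opens it at the C2–O bond and tautomerises it to the 3-hydroxyflavone, returning to the route at 16.

Step 2. The second borylation on the electron-rich ring may stall, protodebromination or protodeboronation may give mono-functionalised material, and the following basic peroxide step risks over-oxidation of the resorcinol. Fallback: from 2, palladium-catalysed C–O coupling with benzyl alcohol ([(allyl)PdCl]2, RockPhos, Cs2CO3, toluene, 90 °C) should give 1,5-bis(benzyloxy)-2,3,4-trimethoxybenzene F4. Hydrogenolysis (H2, Pd/C, EtOAc, rt) then frees both phenols under neutral, non-oxidising conditions and returns to the route at 4.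

**Further compounds**
F1 | step 6 | 1-(2,6-dihydroxy-3,4,5-trimethoxyphenyl)ethan-1-one | CC(=O)c1c(O)c(OC)c(OC)c(OC)c1O
F2 | step 6 | 1-[4-(benzyloxy)phenyl]-3-(2,6-dihydroxy-3,4,5-trimethoxyphenyl)propane-1,3-dione | O=C(CC(=O)c1c(O)c(OC)c(OC)c(OC)c1O)c1ccc(OCc2ccccc2)cc1
F3 | step 8 | 4',5-bis(benzyloxy)-6,7,8-trimethoxyflavone 2,3-epoxide (racemic, cis-fused) | O=C1c2c(OCc3ccccc3)c(OC)c(OC)c(OC)c2OC2(c3ccc(OCc4ccccc4)cc3)OC12
F4 | step 2 | 1,5-bis(benzyloxy)-2,3,4-trimethoxybenzene | COc1c(OCc2ccccc2)cc(OCc2ccccc2)c(OC)c1OC
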